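## Retrosynthetic overview

1. Numbering follows cyclopenta[c]pyran (C1 coumarinyl, O2, C3 acyl, C4‑Me, C4a/C7a fusion, C7‑Me; coumarin atoms primed). The plan rests on the C4–C4a bond, the single link between the tetrasubstituted C3=C4 enol ether of the dihydropyran ring and the fusion carbon of the cyclopentane ring. Once C1, C7a and C7 are in place, C4a is the only centre this bond creates.
2. Endgame: the senecioyl ketone comes from the C3 Weinreb amide and an isobutenyl Grignard reagent, run on the free 4'-hydroxycoumarin so that its magnesium salt shields the lactone. The 4'-OH comes from 4'-OMe by chloride demethylation.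
3. Key disconnection: the dihydropyran closes by 6‑exo addition of a C4 vinyl radical, drawn from an E/Z β‑bromo‑α‑alkoxy enamide, to C4a=C5 of a cyclopentene attached at C7a.
4. O2–C3 comes from Rh O–H insertion of a diazoacetoacetamide followed by deoxybromination at C4. C1–C7a comes from anti‑selective allylboration of the 3'-formylcoumarin with an acyclic (E)‑allylboronate that carries C7, followed by RCM. A cyclopentenylboronate is necessarily Z and would give the C1 epimer.
5. Ring order: coumarin (step 1), cyclopentene (step 12), dihydropyran (step 15).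

Key step: step 15

Assumption: (R)‑TRIP is taken to direct an (E)‑allyl pinacolboronate to the Re face of aldehyde 5, as it does with aryl aldehydes. Re‑face attack corresponds to (1R).

## Route

Step 1
Reactants: 1 2'-hydroxy-6'-methylacetophenone
Product: 2 4-hydroxy-5-methylcoumarin
Conditions: NaH (3 equiv), (EtO)2CO, PhMe, 110 °C; aq HCl
Reagents that add atoms: diethyl carbonate CCOC(=O)OCC
Why: Claisen-type C‑acylation of the methyl ketone enolate by diethyl carbonate followed by lactonisation onto the phenoxide is the standard entry to 4‑hydroxycoumarins, and the 6'-methyl group ends up at C5'.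

Step 2
Reactants: 2 4-hydroxy-5-methylcoumarin
Product: 4 4-chloro-5-methyl-2-oxo-2H-chromene-3-carbaldehyde, via iminium chloride 3 (not isolated)
Conditions: POCl3 (3 equiv), DMF, 0 to 60 °C; ice-water
Reagents that add atoms: N,N-dimethylformamide CN(C)C=O; phosphoryl chloride O=P(Cl)(Cl)Cl; water O
Why: Vilsmeier–Haack haloformylation, in which the nucleophilic enol carbon C3' attacks the chloroiminium salt, the vinylogous acid OH at C4' is exchanged for chloride, and aqueous hydrolysis of 3 frees the aldehyde.

Step 3
Reactants: 4 4-chloro-5-methyl-2-oxo-2H-chromene-3-carbaldehyde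
Product: 5 4-methoxy-5-methyl-2-oxo-2H-chromene-3-carbaldehyde
Conditions: NaOMe (1.0 equiv), MeOH–THF, −10 to 0 °C
Reagents that add atoms: sodium methoxide C[O-].[Na+]
Why: Addition–elimination (vinylic nucleophilic substitution) at C4' of a β‑chlorovinyl aldehyde activated by both the formyl and lactone carbonyls should replace chloride by methoxide at low temperature, while methoxide attack at the formyl or lactone carbon is reversible.

Step 4
Reactants: 6 (R)-4-benzyl-3-propionyloxazolidin-2-one
Product: 7 (R)-4-benzyl-3-[(S)-2-methylpent-4-enoyl]oxazolidin-2-one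
Conditions: NaHMDS, THF, −78 °C; allyl iodide, −78 to −45 °C
Reagents that add atoms: allyl iodide C=CCI
Why: Evans asymmetric alkylation, in which the chelated (Z)‑sodium enolate is shielded on one face by the benzyl group of the (R)‑auxiliary, so allyl iodide enters from the other face and sets the future C7 as (S).

Step 5
Reactants: 7 (R)-4-benzyl-3-[(S)-2-methylpent-4-enoyl]oxazolidin-2-one
Product: 8 (S)-2-methylpent-4-en-1-ol
Conditions: LiBH4, H2O (1 equiv), Et2O, 0 °C; aq NaOH
Reagents that add atoms: none
Why: Reductive removal of the auxiliary by hydride attack at the exocyclic imide carbonyl reduces the transient aldehyde stage faster than it can enolise, so the α‑centre is kept.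

Step 6
Reactants: 8 (S)-2-methylpent-4-en-1-ol
Product: 9 (S)-2-methylpent-4-enal
Conditions: Dess–Martin periodinane, CH2Cl2, 0 °C to rt; used at once
Reagents that add atoms: none
Why: Dess–Martin oxidation stops at the aldehyde under nearly neutral conditions in which α‑branched aldehydes keep their configuration.

Step 7
Reactants: 9 (S)-2-methylpent-4-enal
Product: 10 2-[(1E,3S)-3-methylhexa-1,5-dien-1-yl]-4,4,5,5-tetramethyl-1,3,2-dioxaborolane
Conditions: Cl2CHBpin, CrCl2, LiI, THF, rt
Reagents that add atoms: 2-(dichloromethyl)-4,4,5,5-tetramethyl-1,3,2-dioxaborolane ClC(Cl)B1OC(C)(C)C(C)(C)O1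
Why: Takai–Utimoto chromium(II) olefination with a gem‑dihalomethylboronate uses a non‑basic gem‑dichromium reagent that adds to the aldehyde without epimerising C7, eliminates to the (E)‑alkenylboronate and leaves the terminal alkene untouched.

Step 8
Reactants: 10 2-[(1E,3S)-3-methylhexa-1,5-dien-1-yl]-4,4,5,5-tetramethyl-1,3,2-dioxaborolane
Product: 12 2-[(2E,4S)-4-methylhepta-2,6-dien-1-yl]-4,4,5,5-tetramethyl-1,3,2-dioxaborolane, via boron ate complex 11 (not isolated)
Conditions: ICH2Cl, n-BuLi, THF, −78 °C to rt
Reagents that add atoms: chloroiodomethane ClCI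
Why: Matteson homologation, in which chloromethyllithium made in situ adds to boron and the alkenyl group of 11 migrates 1,2 with loss of chloride and retention of the E geometry, turning the alkenylboronate into the allylboronate.

Step 9
Reactants: 13 2,2,6-trimethyl-4H-1,3-dioxin-4-one
Product: 15 N-methoxy-N-methyl-3-oxobutanamide, via acetylketene 14 (not isolated)
Conditions: MeNH(OMe)·HCl, Et3N, PhMe, 110 °C, sealed tube
Reagents that add atoms: N,O-dimethylhydroxylamine hydrochloride CNOC.Cl
Why: Thermal retro‑hetero‑Diels–Alder cleavage of the dioxinone releases acetylketene, which the amine traps at the ketene carbon (acetoacetylation) faster than it dimerises.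

Step 10
Reactants: 15 N-methoxy-N-methyl-3-oxobutanamide
Product: 16 2-diazo-N-methoxy-N-methyl-3-oxobutanamide
Conditions: p-ABSA, Et3N, MeCN, 0 °C to rt
Reagents that add atoms: 4-acetamidobenzenesulfonyl azide CC(=O)Nc1ccc(cc1)S(=O)(=O)N=[N+]=[N-]
Why: Regitz diazo transfer to the activated methylene of a 1,3‑dicarbonyl compound proceeds under mild amine base.

Step 11
Reactants: 5 4-methoxy-5-methyl-2-oxo-2H-chromene-3-carbaldehyde; 12 2-[(2E,4S)-4-methylhepta-2,6-dien-1-yl]-4,4,5,5-tetramethyl-1,3,2-dioxaborolane
Product: 18 3-[(1R,2S,3S)-2-ethenyl-1-hydroxy-3-methylhex-5-en-1-yl]-4-methoxy-5-methyl-2H-chromen-2-one, via O-boryl adduct 17 (not isolated)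
Conditions: (R)-TRIP (10 mol %), 4 Å MS, PhMe, −30 °C; aq NaHCO3
Reagents that add atoms: none
Why: Chiral‑phosphoric‑acid‑catalysed allylboration through a closed Zimmerman–Traxler chair, in which the E geometry of 12 places C7 equatorial and so gives the anti C1/C7a relationship of the target (O2 and C7 on opposite sides of the C3'–C1–C7a–C4a zigzag), while the catalyst selects the Re face of 5 and thereby (1R) with the matching C7a configuration, the small methyl/allyl difference at C7 exerting little bias of its own.

Step 12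
Reactants: 18 3-[(1R,2S,3S)-2-ethenyl-1-hydroxy-3-methylhex-5-en-1-yl]-4-methoxy-5-methyl-2H-chromen-2-one
Product: 19 3-{(R)-hydroxy[(1R,5S)-5-methylcyclopent-2-en-1-yl]methyl}-4-methoxy-5-methyl-2H-chromen-2-one
Conditions: Grubbs II (3 mol %), CH2Cl2 (0.01 M), 40 °C
Reagents that add atoms: none
Why: Ring‑closing metathesis of the 1,6‑diene (vinyl on C7a, allyl on C7) closes the five‑membered ring as the C4a=C5 alkene with loss of ethene, touches no stereocentre, and so leaves the C7 methyl trans to the C1 side chain, the tetrasubstituted C3'=C4' bond being no metathesis partner.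

Step 13
Reactants: 19 3-{(R)-hydroxy[(1R,5S)-5-methylcyclopent-2-en-1-yl]methyl}-4-methoxy-5-methyl-2H-chromen-2-one; 16 2-diazo-N-methoxy-N-methyl-3-oxobutanamide
Product: 20 2-{(R)-(4-methoxy-5-methyl-2-oxo-2H-chromen-3-yl)[(1R,5S)-5-methylcyclopent-2-en-1-yl]methoxy}-N-methoxy-N-methyl-3-oxobutanamide (epimers at the new α-carbon)
Conditions: Rh2(OAc)4 (2 mol %), PhH, 80 °C, slow addition of 16 (2 equiv)
Reagents that add atoms: none
Why: Rhodium‑carbenoid O–H insertion (oxonium ylide, then proton shift) of an acceptor/acceptor diazo compound is neutral, does not break the C1–O bond and so retains (1R), outpaces cyclopropanation of a 1,2‑disubstituted alkene, and creates an α‑centre that is erased in the next step.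

Step 14
Reactants: 20 2-{(R)-(4-methoxy-5-methyl-2-oxo-2H-chromen-3-yl)[(1R,5S)-5-methylcyclopent-2-en-1-yl]methoxy}-N-methoxy-N-methyl-3-oxobutanamide
Product: 22 (E/Z)-3-bromo-2-{(R)-(4-methoxy-5-methyl-2-oxo-2H-chromen-3-yl)[(1R,5S)-5-methylcyclopent-2-en-1-yl]methoxy}-N-methoxy-N-methylbut-2-enamide, via enoxyphosphonium bromide 21 (not isolated)
Conditions: Ph3PBr2 (1.5 equiv), Et3N (2 equiv), CH2Cl2, 0 °C to rt
Reagents that add atoms: dibromotriphenylphosphorane BrP(Br)(c1ccccc1)(c1ccccc1)c1ccccc1
Why: Halophosphonium deoxybromination of an enolisable 1,3‑dicarbonyl compound, in which the enolate oxygen attacks phosphorus, bromide adds to the cationically activated β‑carbon C4 and Ph3PO leaves (addition–elimination), while Et3N keeps the medium non‑acidic for the ionisable C1–O bond and the alkene geometry is of no consequence.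

Step 15
Reactants: 22 (E/Z)-3-bromo-2-{(R)-(4-methoxy-5-methyl-2-oxo-2H-chromen-3-yl)[(1R,5S)-5-methylcyclopent-2-en-1-yl]methoxy}-N-methoxy-N-methylbut-2-enamide
Product: 23 (1R,4aS,7S,7aR)-N-methoxy-1-(4-methoxy-5-methyl-2-oxo-2H-chromen-3-yl)-N,4,7-trimethyl-1,4a,5,6,7,7a-hexahydrocyclopenta[c]pyran-3-carboxamide
Conditions: Bu3SnH (1.3 equiv) + AIBN (0.2 equiv) by syringe pump (6 h), PhH (0.01 M), 80 °C
Reagents that add atoms: none
Why: Bu3Sn• takes bromine from either isomer of 22 to give a bent σ‑vinyl radical at C4 whose inversion is far faster than ring closure, so the invertomer with its orbital on the O2 side is drained by addition to C4a, both bromides converge on 23, and the secondary C5 radical takes hydrogen from the stannane and carries the chain. The closest known reaction type is the tin‑hydride cyclisation of 1‑bromoalkene‑derived vinyl radicals onto cycloalkenes, which is indifferent to bromide geometry. The dihydropyran closes 6‑exo‑trig (C4, C3, O2, C1, C7a and C4a in the ring, C5 outside it). C4a is controlled by C7a, because the O2–C1–C7a tether reaches only the cyclopentene face that bears C1, so C4 and C1 end up cis (cis fusion, 4aS) and C5 becomes a CH2 with no further centre. The step needs 6‑exo over 7‑endo attack (bonding at C5 would build a strained bridged oxabicycle), and it needs addition to outrun both direct reduction and 1,5‑hydrogen transfer from the allylic C7a–H; low stationary stannane concentration serves the first, and the anti C1/C7a configuration serves the second, since it holds the coumarin pseudo‑equatorial in the addition array but would force it pseudo‑axial in the hydrogen‑transfer array. The coumarin C3'=C4' bond is tetrasubstituted, screened by the 5'-methyl group and reachable at C3' only through a strained five‑membered array containing C3=C4, and the amide form of the acyl group leaves no other unhindered alkene within reach.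

Step 16
Reactants: 23 (1R,4aS,7S,7aR)-N-methoxy-1-(4-methoxy-5-methyl-2-oxo-2H-chromen-3-yl)-N,4,7-trimethyl-1,4a,5,6,7,7a-hexahydrocyclopenta[c]pyran-3-carboxamide
Product: 24 (1R,4aS,7S,7aR)-1-(4-hydroxy-5-methyl-2-oxo-2H-chromen-3-yl)-N-methoxy-N,4,7-trimethyl-1,4a,5,6,7,7a-hexahydrocyclopenta[c]pyran-3-carboxamide
Conditions: LiCl (5 equiv), DMSO, 70 °C; cold dilute HCl
Reagents that add atoms: none
Why: SN2 demethylation of a vinylogous methyl ester, in which the 4'-oxidocoumarin is a carboxylate‑like leaving group so that chloride attacks only this O‑methyl carbon, leaving the N–OMe group, the enol ether and all stereocentres untouched, and running it before the ketone is installed keeps the nucleophile away from the dienone.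

Step 17
Reactants: 24 (1R,4aS,7S,7aR)-1-(4-hydroxy-5-methyl-2-oxo-2H-chromen-3-yl)-N-methoxy-N,4,7-trimethyl-1,4a,5,6,7,7a-hexahydrocyclopenta[c]pyran-3-carboxamide; 25 2-methylprop-1-enylmagnesium bromide
Product: 27 4-hydroxy-5-methyl-3-[(1R,4aS,7S,7aR)-4,7-dimethyl-3-(3-methylbut-2-enoyl)-1,4a,5,6,7,7a-hexahydrocyclopenta[c]pyran-1-yl]-2H-chromen-2-one, via magnesium hemiaminal 26 (not isolated)
Conditions: 25 (3.5 equiv), THF, −20 to 0 °C; cold 0.5 M HCl
Reagents that add atoms: none
Why: Weinreb ketone synthesis, in which the first equivalent of 25 deprotonates the 4'-OH to a magnesium coumarinate whose delocalised charge shields C2' and C4', a further equivalent adds to the amide, and the N‑methoxy chelate 26 holds until the quench so that no tertiary alcohol forms and no stereocentre is touched.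

## Compound list

1 | 2'-hydroxy-6'-methylacetophenone | CC(=O)c1c(C)cccc1O | starting material
2 | 4-hydroxy-5-methylcoumarin | O=c1cc(O)c2c(C)cccc2o1 | intermediate
3 | [(4-chloro-5-methyl-2-oxo-2H-chromen-3-yl)methylidene]dimethylammonium chloride | C[N+](C)=Cc1c(Cl)c2c(C)cccc2oc1=O.[Cl-] | intermediate
4 | 4-chloro-5-methyl-2-oxo-2H-chromene-3-carbaldehyde | O=Cc1c(Cl)c2c(C)cccc2oc1=O | intermediate
5 | 4-methoxy-5-methyl-2-oxo-2H-chromene-3-carbaldehyde | O=Cc1c(OC)c2c(C)cccc2oc1=O | intermediate
6 | (R)-4-benzyl-3-propionyloxazolidin-2-one | CCC(=O)N1[C@H](Cc2ccccc2)COC1=O | starting material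
7 | (R)-4-benzyl-3-[(S)-2-methylpent-4-enoyl]oxazolidin-2-one | C=CC[C@H](C)C(=O)N1[C@H](Cc2ccccc2)COC1=O | intermediate
8 | (S)-2-methylpent-4-en-1-ol | C=CC[C@H](C)CO | intermediate
9 | (S)-2-methylpent-4-enal | C=CC[C@H](C)C=O | intermediate
10 | 2-[(1E,3S)-3-methylhexa-1,5-dien-1-yl]-4,4,5,5-tetramethyl-1,3,2-dioxaborolane | C=CC[C@H](C)/C=C/B1OC(C)(C)C(C)(C)O1 | intermediate
11 | lithium (chloromethyl)[(1E,3S)-3-methylhexa-1,5-dien-1-yl](pinacolato)borate | [Li+].ClC[B-]1(/C=C/[C@@H](C)CC=C)OC(C)(C)C(C)(C)O1 | intermediate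
12 | 2-[(2E,4S)-4-methylhepta-2,6-dien-1-yl]-4,4,5,5-tetramethyl-1,3,2-dioxaborolane | C=CC[C@H](C)/C=C/CB1OC(C)(C)C(C)(C)O1 | intermediate
13 | 2,2,6-trimethyl-4H-1,3-dioxin-4-one | CC1=CC(=O)OC(C)(C)O1 | starting material
14 | acetylketene | CC(=O)C=C=O | intermediate
15 | N-methoxy-N-methyl-3-oxobutanamide | CC(=O)CC(=O)N(C)OC | intermediate
16 | 2-diazo-N-methoxy-N-methyl-3-oxobutanamide | CC(=O)C(=[N+]=[N-])C(=O)N(C)OC | intermediate
17 | pinacol borate ester (O-Bpin) of 18 | CC1(C)OB(O[C@@H](c2c(OC)c3c(C)cccc3oc2=O)[C@@H](C=C)[C@@H](C)CC=C)OC1(C)C | intermediate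
18 | 3-[(1R,2S,3S)-2-ethenyl-1-hydroxy-3-methylhex-5-en-1-yl]-4-methoxy-5-methyl-2H-chromen-2-one | O[C@@H](c1c(OC)c2c(C)cccc2oc1=O)[C@@H](C=C)[C@@H](C)CC=C | intermediate
19 | 3-{(R)-hydroxy[(1R,5S)-5-methylcyclopent-2-en-1-yl]methyl}-4-methoxy-5-methyl-2H-chromen-2-one | O[C@@H](c1c(OC)c2c(C)cccc2oc1=O)[C@H]1C=CC[C@@H]1C | intermediate
20 | α-alkoxy-β-keto Weinreb amide (ether of 19, epimers at the α-carbon) | CON(C)C(=O)C(C(C)=O)O[C@@H](c1c(OC)c2c(C)cccc2oc1=O)[C@H]1C=CC[C@@H]1C | intermediate
21 | enoxy(triphenyl)phosphonium bromide of 20 | CON(C)C(=O)C(=C(C)O[P+](c1ccccc1)(c1ccccc1)c1ccccc1)O[C@@H](c1c(OC)c2c(C)cccc2oc1=O)[C@H]1C=CC[C@@H]1C.[Br-] | intermediate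
22 | E/Z bromoalkenyl ether (radical precursor) | CON(C)C(=O)C(=C(C)Br)O[C@@H](c1c(OC)c2c(C)cccc2oc1=O)[C@H]1C=CC[C@@H]1C | intermediate
23 | (1R,4aS,7S,7aR) bicyclic C3 Weinreb amide, 4'-OMe | CON(C)C(=O)C1=C(C)[C@H]2CC[C@H](C)[C@H]2[C@H](c2c(OC)c3c(C)cccc3oc2=O)O1 | intermediate
24 | (1R,4aS,7S,7aR) bicyclic C3 Weinreb amide, 4'-OH | CON(C)C(=O)C1=C(C)[C@H]2CC[C@H](C)[C@H]2[C@H](c2c(O)c3c(C)cccc3oc2=O)O1 | intermediate
25 | 2-methylprop-1-enylmagnesium bromide | CC(C)=C[Mg]Br | starting material
26 | bis(bromomagnesium) hemiaminal adduct of 24 | CON(C)C(O[Mg]Br)(C=C(C)C)C1=C(C)[C@H]2CC[C@H](C)[C@H]2[C@H](c2c(O[Mg]Br)c3c(C)cccc3oc2=O)O1 | intermediate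
27 | CNP0297827.1 | CC(C)=CC(=O)C1=C(C)[C@H]2CC[C@H](C)[C@H]2[C@H](c2c(O)c3c(C)cccc3oc2=O)O1 | target

## Step count and risks

Total steps: 17. Longest linear sequence: 12 (steps 4–8, then 11–17).

**Step 15 (key step).** The C4 vinyl radical may be consumed by hydrogen transfer, either from the stannane or intramolecularly from the allylic C7a–H, before it adds to C4a. The C5 radical may also re‑add to the new C3=C4 bond (homoallyl/cyclopropylcarbinyl rearrangement) when hydrogen delivery is slow.

The fallback sets out from 22 and forms the same C4–C4a bond by an intramolecular Heck reaction (Pd(OAc)2, PPh3, Ag2CO3, MeCN, 80 °C). The 6‑exo syn‑carbopalladation occurs on the face that bears C1. Because H4a lies anti to palladium, β‑hydride elimination can run only toward C6 and should give the 5,6‑didehydro bicyclic Weinreb amide F1. Diimide (2‑nitrobenzenesulfonyl hydrazide, Et3N) should then saturate only the disubstituted ring alkene, and the route is rejoined at 23. In this mode only (Z)‑22 (Br cis to O2) can cyclise, so the E isomer would have to be separated and re‑equilibrated.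

**Step 14.** O‑phosphonium activation of the hindered α‑alkoxy β‑keto amide may be slow. It may also be diverted to C‑bromination of the enolate or to ionisation of the C1–O bond.

The fallback sets out from 20. The sodium enolate (NaH, THF, 0 °C) is O‑sulfonylated with N‑(5‑chloro‑2‑pyridyl)triflimide to the enol triflate F2. Coupling with hexamethylditin (Pd(PPh3)4, LiCl, THF, 60 °C) gives the C4 trimethylstannane F3. Bromodestannylation with NBS at −78 °C, where ipso attack at the vinyl–tin bond should outrun reaction at the ring alkene, rejoins the route at 22. Any scrambling of alkene geometry on the way is harmless.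

**Step 11.** Facial selectivity may be poor or turnover slow, because the formyl group of 5 is flanked on both sides and is electronically damped by the 4'-methoxy group, and the γ‑substituent of 12 is branched.

The fallback sets out from 5 and 12 and replaces catalyst control with resolution through the resident C7 centre. The uncatalysed allylboration (PhMe, rt to 40 °C) still passes through the chair, so only the two anti adducts should form. These are 17, hydrolysed to 18, and the C1,C7a‑inverted O‑boryl adduct F4, hydrolysed to the diastereomeric diene alcohol F5. Metathesis of the mixture under the conditions of step 12 should give 19 together with the cis‑ring carbinol F6. The trans and cis ring diastereomers should separate by chromatography, and the route is rejoined at 19.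

## Further compounds

F1 | step 15 | (1R,4aS,7S,7aR)-N-methoxy-1-(4-methoxy-5-methyl-2-oxo-2H-chromen-3-yl)-N,4,7-trimethyl-1,4a,7,7a-tetrahydrocyclopenta[c]pyran-3-carboxamide | CON(C)C(=O)C1=C(C)[C@H]2C=C[C@H](C)[C@H]2[C@H](c2c(OC)c3c(C)cccc3oc2=O)O1
F2 | step 14 | E/Z enol triflate of 20 | CON(C)C(=O)C(=C(C)OS(=O)(=O)C(F)(F)F)O[C@@H](c1c(OC)c2c(C)cccc2oc1=O)[C@H]1C=CC[C@@H]1C
F3 | step 14 | E/Z C4 trimethylstannyl alkenyl ether | CON(C)C(=O)C(=C(C)[Sn](C)(C)C)O[C@@H](c1c(OC)c2c(C)cccc2oc1=O)[C@H]1C=CC[C@@H]1C
F4 | step 11 | pinacol borate ester (O-Bpin) of F5 | CC1(C)OB(O[C@H](c2c(OC)c3c(C)cccc3oc2=O)[C@H](C=C)[C@@H](C)CC=C)OC1(C)C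
F5 | step 11 | 3-[(1S,2R,3S)-2-ethenyl-1-hydroxy-3-methylhex-5-en-1-yl]-4-methoxy-5-methyl-2H-chromen-2-one | O[C@H](c1c(OC)c2c(C)cccc2oc1=O)[C@H](C=C)[C@@H](C)CC=C
F6 | step 11 | 3-{(S)-hydroxy[(1S,5S)-5-methylcyclopent-2-en-1-yl]methyl}-4-methoxy-5-methyl-2H-chromen-2-one | O[C@H](c1c(OC)c2c(C)cccc2oc1=O)[C@@H]1C=CC[C@@H]1C
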